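The data stem from a simulated flask for an exercise; the scatter is artificial.

The target does not keep: in the epsilon run it read 25.9% at 2.50 h and 11.9% at 8.00 h, while over-reaction product climbed to 42.1%. I had to decide how the next charge goes in, so I compared the set-ups by the share of target in target plus over-reaction product, its selectivity.

| setting | epsilon | zeta | Wednesday's | Monday's | Saturday's |
|---|---|---|---|---|---|
| starting material | 0.10 M | 0.10 M | 0.10 M | 0.10 M | 0.10 M (fed, over 4.00 h) |
| enzyme | 10 µM | 5 µM | 10 µM | 10 µM | 10 µM |
| remark | run made earlier | run made earlier | everything together in a closed stirred flask, run for 8.0 h | one stirred flow tank at steady state, fed with the mixture as stated, mean residence time 8.0 h | all but starting material at the start; starting material goes in evenly over 4.00 h, the run ends at 8.0 h |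
| time |  |  | 8.0 h |  | 8.0 h |

epsilon run (percent of the starting material charged)

| time / h | target / % | over-reaction product / % |
|---|---|---|
| 0.667 | 14.0 | 1.4 |
| 1.00 | 16.4 | 3.0 |
| 1.33 | 20.7 | 4.9 |
| 2.50 | 25.9 | 10.3 |
| 3.00 | 24.7 | 16.2 |
| 5.00 | 20.7 | 28.9 |
| 8.00 | 11.9 | 42.1 |

zeta run (percent of the starting material charged)

| time / min | target / % | over-reaction product / % |
|---|---|---|
| 8.00 | 1.4 | 0 |
| 12.0 | 2.8 | 0 |
| 20.0 | 3.9 | 0 |
| 25.0 | 5.6 | 1.6 |
| 40.0 | 6.6 | 1.2 |
| 60.0 | 10.6 | 3.0 |
| 90.0 | 11.3 | 2.2 |

(standard deviation of a reading: 1 percentage point)

- the stated concentrations are those of everything mixed, before any reaction; amounts are the same in each set-up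
- the earlier runs were read with a standard deviation of 1 percentage point
- reactions considered so far: starting material + enzyme -> target + enzyme; starting material <-> dormant form; 2 enzyme -> spent catalyst; target -> over-reaction product
- the feed brings no volume worth counting
- the earlier runs were made in a closed, stirred flask

- the set-up with the highest share of target in all that became target or over-reaction product, at the outlet or at the end ("none" if the first two lie within 2 percentage points) (Wednesday's / Monday's / Saturday's / none)
- share of target in all that became target or over-reaction product, at the outlet or at the end, Wednesday's
- share of target in all that became target or over-reaction product, at the outlet or at the end, Monday's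
- share of target in all that became target or over-reaction product, at the outlet or at the end, Saturday's

I kept the charge and chose the way in by one number. Trapezoids through the epsilon readings, starting from zero, gave 3.56 h: the target lifetime, the area under the target curve divided by the over-reaction product made over the same time. The listed step from target to over-reaction product involves no enzyme, so I carried this number between vessels.

Wednesday's repeats the epsilon charge, so its last reading gave a share of 22.0%. That is what target of a single age 5.39 h would show. In Monday's tank at steady state, over-reaction product leaves at target times residence time over lifetime, so the share is 30.8%. Saturday's even feed delays the mean entry of starting material by 2.00 h. If target formation shifted by the same amount, the share would be 38.6%. That beat Monday's by 7.8 percentage points, more than the margin of 2 points, so I chose the feed.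

The forecast also named Saturday's, with 24%, 31% and 37% for Wednesday's, Monday's and Saturday's, reasoning that “feeding delays formation, so target is younger at the end”; my Saturday's figure stood 1.6 points above its own.

The simulation gave Saturday's, with 23.6%, 31.6% and 35.7% in that order, so my Saturday's figure stood 2.9 points high.

    starting material + enzyme → target + enzyme, rate k1*[starting material]^1.5*[enzyme]/(1 + ([starting material]/Kh1)^1.5) (0.0860 M, k = 1.90 × 10⁵ M⁻¹·⁵ h⁻¹)
    starting material ⇌ dormant form (K = 2.30, k = 0.260 h⁻¹)
    2 enzyme → spent catalyst (k = 3100 M⁻¹ h⁻¹)
    target → over-reaction product (k = 0.270 h⁻¹)

Saturday's had not come to rest at 8.00 h. Left until 80.0 h, it held 0.508% target and 80.6% over-reaction product, a share of 0.626%, with 5.47% starting material and 13.4% dormant form still waiting. The added 72.0 h came to 20.2 of my target lifetimes, and in them Saturday's over-reaction product gained 50 points. Wednesday's at 80.0 h held 0.447% target, a share of 0.541%, with 5.02% starting material and 12.3% dormant form still there.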